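**Plan**

1. The target is read as drawn: ring A (guaiacyl) on furofuran C1, ring B (the benzofuran arene) on furofuran C4, ring C (guaiacyl) on benzofuran C2. The benzofuran is 2,3-cis (2S,3S) and both aryl groups of the furofuran are endo (1S,3aS,4S,6aS).
2. Cuts: furofuran O2–C1 and O5–C4 (back to diketo diol 28), then C1–C6a (conjugate addition) and C4–C3a (aldol), which gives dithiane 18, butenolide 22 and aldehyde 15. In 15 the benzofuran C3–C3a bond is cut (key step), then O1–C2 (phenoxide opening of an epoxy alcohol), which gives 4 and 6.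
3. Enabling feature: benzofuran C3 carries CH2OH and is bonded to C3a, the arene carbon ortho to ring oxygen O1. This is the array left when an aryl ether lithiated ortho to oxygen opens a tethered terminal epoxide at its inner carbon.
4. Ring order forward: the dihydrofuran ring of the benzofuran closes first (step 9), the open chain C1–C6a–C3a–C4 is then assembled (step 16), and both tetrahydrofuran rings close together last (step 20).
5. Stereochemistry: benzofuran C2/C3 come from a Sharpless epoxidation with L-(+)-tartrate, relayed by three SN2 inversions (steps 5, 8, 9). Furofuran C3a/C6a come from the (5S)-menthyloxybutenolide made from (+)-menthol. Furofuran C1/C4 come from hydride delivery to the convex face of bicyclic oxocarbenium ions.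

Key step: step 9

Remark: the carbinol carbon created in step 16 is expected as an epimer mixture and is left open in 25 and 26, because step 18 oxidises it to the ketone.

Abbreviations in names: Ar = 3-methoxy-4-(prop-2-enyloxy)phenyl; Men = (1S,2R,5S)-5-methyl-2-(propan-2-yl)cyclohexyl; pivalate = 2,2-dimethylpropanoate.

**Route**

Step 1
Reactants: 1 ferulic acid, (2E)-3-(4-hydroxy-3-methoxyphenyl)prop-2-enoic acid
Product: 2 prop-2-enyl (2E)-3-Ar-prop-2-enoate
Conditions: allyl bromide (2.5 equiv), K2CO3, DMF, 50 °C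
Reagents that add atoms: allyl bromide, C=CCBr
Why: Williamson-type O-alkylation of the phenoxide and the carboxylate by allyl bromide installs the phenol protecting group and the ester in one operation.

Step 2
Reactants: 2 prop-2-enyl (2E)-3-Ar-prop-2-enoate
Product: 3 (2E)-3-Ar-prop-2-en-1-ol
Conditions: i-Bu2AlH (3 equiv), CH2Cl2, −78 °C; aqueous potassium sodium tartrate work-up
Reagents that add atoms: none
Why: 1,2-Reduction of the conjugated ester by the aluminium hydride at low temperature gives the (E)-allylic alcohol and touches neither alkene.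

Step 3
Reactants: 3 (2E)-3-Ar-prop-2-en-1-ol
Product: 4 [(2S,3S)-3-Ar-oxiran-2-yl]methanol
Conditions: Ti(OiPr)4 (10 mol %), L-(+)-diethyl tartrate (12 mol %), t-BuOOH, 4 Å molecular sieves, CH2Cl2, −20 °C; non-acidic work-up, product used without chromatography on silica
Reagents that add atoms: tert-butyl hydroperoxide, CC(C)(C)OO
Why: Sharpless asymmetric epoxidation, in which the titanium tartrate complex binds the allylic hydroxyl and with L-(+)-tartrate delivers oxygen to the alkene face that gives the (2S,3S)-epoxide, while the allyl ether alkene has no directing hydroxyl and is left alone.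

Step 4
Reactants: 5 5-bromovanillin, 3-bromo-4-hydroxy-5-methoxybenzaldehyde
Product: 6 2-bromo-4-(1,3-dioxolan-2-yl)-6-methoxyphenol
Conditions: ethylene glycol, TsOH·H2O (cat.), toluene, reflux, Dean–Stark trap
Reagents that add atoms: ethane-1,2-diol, OCCO
Why: Acid-catalysed acetalisation with azeotropic removal of water masks the aldehyde against the hydroxide, alkoxide and organolithium reagents used later.

Step 5
Reactants: 4 [(2S,3S)-3-Ar-oxiran-2-yl]methanol; 6 2-bromo-4-(1,3-dioxolan-2-yl)-6-methoxyphenol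
Product: 7 (2S,3R)-3-[2-bromo-4-(1,3-dioxolan-2-yl)-6-methoxyphenoxy]-3-Ar-propane-1,2-diol
Conditions: 6 (2 equiv), NaOH (2 equiv), H2O/1,4-dioxane, 70 °C
Reagents that add atoms: none
Why: Base-mediated SN2 opening of a trans-3-aryl-2,3-epoxy alcohol by an aryloxide, which attacks the activated benzylic carbon with inversion under alkaline, non-ionising conditions, so that the (2S,3S)-epoxide gives the (2S,3R)-diol with C2 untouched.

Step 6
Reactants: 7 (2S,3R)-3-[2-bromo-4-(1,3-dioxolan-2-yl)-6-methoxyphenoxy]-3-Ar-propane-1,2-diol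
Product: 8 (2S,3R)-3-[2-bromo-4-(1,3-dioxolan-2-yl)-6-methoxyphenoxy]-2-hydroxy-3-Ar-propyl pivalate
Conditions: pivaloyl chloride (1.1 equiv), pyridine, CH2Cl2, −10 to 0 °C
Reagents that add atoms: pivaloyl chloride, CC(C)(C)C(Cl)=O
Why: Sterically controlled acylation, in which the bulky acid chloride esterifies the primary hydroxyl of the 1,2-diol and leaves the hindered secondary one free.

Step 7
Reactants: 8 (2S,3R)-3-[2-bromo-4-(1,3-dioxolan-2-yl)-6-methoxyphenoxy]-2-hydroxy-3-Ar-propyl pivalate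
Product: 9 (2S,3R)-3-[2-bromo-4-(1,3-dioxolan-2-yl)-6-methoxyphenoxy]-2-(methylsulfonyloxy)-3-Ar-propyl pivalate
Conditions: methanesulfonyl chloride, Et3N, CH2Cl2, 0 °C
Reagents that add atoms: methanesulfonyl chloride, CS(Cl)(=O)=O
Why: Sulfonylation turns the secondary hydroxyl into a leaving group with retention, since only the O–H bond is broken.

Step 8
Reactants: 9 (2S,3R)-3-[2-bromo-4-(1,3-dioxolan-2-yl)-6-methoxyphenoxy]-2-(methylsulfonyloxy)-3-Ar-propyl pivalate
Product: 11 (2R)-2-{(R)-[2-bromo-4-(1,3-dioxolan-2-yl)-6-methoxyphenoxy](Ar)methyl}oxirane, via hydroxy mesylate 10 (not isolated)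
Conditions: NaOMe (1.5 equiv), MeOH/THF, 0 °C to rt
Reagents that add atoms: none
Why: Methoxide transesterifies the pivalate and the freed primary alkoxide displaces the neighbouring mesylate in an intramolecular Williamson etherification (3-exo-tet SN2), which inverts C2 and gives the (R,R)-epoxide.

Step 9
Reactants: 11 (2R)-2-{(R)-[2-bromo-4-(1,3-dioxolan-2-yl)-6-methoxyphenoxy](Ar)methyl}oxirane
Product: 13 [(2S,3S)-2-Ar-5-(1,3-dioxolan-2-yl)-7-methoxy-2,3-dihydro-1-benzofuran-3-yl]methanol (2,3-cis), via aryllithium 12 (not isolated)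
Conditions: t-BuLi (2.1 equiv), THF, −78 °C, then slowly to −20 °C; H2O
Reagents that add atoms: none
Why: Bromine–lithium exchange with t-BuLi at −78 °C is faster than any attack on the epoxide and gives aryllithium 12, metalated ortho to the ether oxygen. The carbanion then opens the tethered terminal epoxide at its inner carbon in an intramolecular SN2 reaction that forms C3–C3a and releases the alkoxide of the C3 hydroxymethyl group; the closest known reaction is the Parham cyclialkylation of ortho-lithiated aryl glycidyl ethers to 2,3-dihydrobenzofuran-3-methanols. The dihydrofuran ring closes in the 5-exo-tet mode, whereas attack at the terminal CH2 would be 6-endo and lead to a chroman-3-ol. C3 is set by backside attack with inversion of the R epoxide carbon and C2 is a spectator, so the (R,R)-epoxide gives the (2S,3S) cis product. The step needs exo regioselectivity and clean inversion: the three-atom tether lets the aryl carbon reach the rear of the inner C–O bond far more easily than that of the terminal one, and no acid or Lewis acid is present that could ionise the benzylic C2–O bond. The allyl ether, the methyl ethers and the dioxolane do not react with an aryllithium at this temperature, and the second equivalent of t-BuLi is consumed by the tert-butyl bromide formed.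

Step 10
Reactants: 13 [(2S,3S)-2-Ar-5-(1,3-dioxolan-2-yl)-7-methoxy-2,3-dihydro-1-benzofuran-3-yl]methanol
Product: 14 [(2S,3S)-2-Ar-5-(1,3-dioxolan-2-yl)-7-methoxy-2,3-dihydro-1-benzofuran-3-yl]methyl pivalate
Conditions: pivaloyl chloride, pyridine, 4-(dimethylamino)pyridine (cat.), CH2Cl2, 0 °C to rt
Reagents that add atoms: pivaloyl chloride, CC(C)(C)C(Cl)=O
Why: Acylation of the primary alcohol removes the acidic proton before the enolate chemistry of step 16; the pivalate has no enolisable hydrogen and is cleaved in passing by LiAlH4 in step 17.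

Step 11
Reactants: 14 [(2S,3S)-2-Ar-5-(1,3-dioxolan-2-yl)-7-methoxy-2,3-dihydro-1-benzofuran-3-yl]methyl pivalate
Product: 15 [(2S,3S)-2-Ar-5-formyl-7-methoxy-2,3-dihydro-1-benzofuran-3-yl]methyl pivalate
Conditions: pyridinium p-toluenesulfonate (cat.), acetone/H2O, 40 °C
Reagents that add atoms: water, O
Why: Mild acid-catalysed acetal hydrolysis, in which the aryl dioxolane (para to the ring oxygen) ionises far more readily than the benzylic aryl ether bond of the cis-dihydrobenzofuran, and the pivalate is inert.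

Step 12
Reactants: 16 vanillin, 4-hydroxy-3-methoxybenzaldehyde
Product: 17 3-methoxy-4-(prop-2-enyloxy)benzaldehyde
Conditions: allyl bromide, K2CO3, DMF, rt
Reagents that add atoms: allyl bromide, C=CCBr
Why: Williamson ether synthesis on the phenoxide.

Step 13
Reactants: 17 3-methoxy-4-(prop-2-enyloxy)benzaldehyde
Product: 18 2-Ar-1,3-dithiane
Conditions: propane-1,3-dithiol, BF3·OEt2 (cat.), CH2Cl2, 0 °C
Reagents that add atoms: propane-1,3-dithiol, SCCCS
Why: Lewis-acid-catalysed dithioacetalisation converts the aldehyde into an acyl anion equivalent (umpolung).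

Step 14
Reactants: 19 furfural, furan-2-carbaldehyde
Product: 20 5-hydroxyfuran-2(5H)-one (racemic)
Conditions: O2, visible light, methylene blue (C16H18ClN3S, cat.), MeOH, rt
Reagents that add atoms: dioxygen, O=O
Why: Dye-sensitised photooxygenation, in which singlet oxygen adds [4+2] to the furan and methanolysis of the endoperoxide expels the formyl carbon as methyl formate.

Step 15
Reactants: 20 5-hydroxyfuran-2(5H)-one; 21 (+)-menthol, (1S,2R,5S)-5-methyl-2-(propan-2-yl)cyclohexan-1-ol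
Product: 22 (5S)-5-(MenO)furan-2(5H)-one
Conditions: TsOH·H2O (cat.), toluene, reflux, Dean–Stark trap; crystallisation from petroleum ether in the presence of the acid
Reagents that add atoms: none
Why: Acid-catalysed acetalisation of the lactol, in which the acetal carbon epimerises under the acid and crystallisation drives the mixture to the single (5S) diastereomer (crystallisation-induced asymmetric transformation).

Step 16
Reactants: 18 2-Ar-1,3-dithiane; 22 (5S)-5-(MenO)furan-2(5H)-one; 15 [(2S,3S)-2-Ar-5-formyl-7-methoxy-2,3-dihydro-1-benzofuran-3-yl]methyl pivalate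
Product: 25 (3R,4S,5S)-3-{hydroxy[(2S,3S)-2-Ar-7-methoxy-3-(pivaloyloxymethyl)-2,3-dihydro-1-benzofuran-5-yl]methyl}-4-(2-Ar-1,3-dithian-2-yl)-5-(MenO)oxolan-2-one (both carbinol epimers), via lithiated dithiane 23 (not isolated), via lactone enolate 24 (not isolated)
Conditions: n-BuLi (1 equiv on 18), THF, −78 to −20 °C; 22, −90 °C; 15 (limiting), −90 to −78 °C; AcOH quench at −78 °C
Reagents that add atoms: none
Why: Tandem conjugate addition–aldol reaction, in which the lithiated dithiane adds to C4 of the butenolide anti to the menthyloxy group (this sets furofuran C6a) and the lactone enolate is trapped by the aldehyde anti to the new substituent (this sets furofuran C3a), giving the 3,4-trans-4,5-trans lactone.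

Step 17
Reactants: 25 (3R,4S,5S)-3-{hydroxy[(2S,3S)-2-Ar-7-methoxy-3-(pivaloyloxymethyl)-2,3-dihydro-1-benzofuran-5-yl]methyl}-4-(2-Ar-1,3-dithian-2-yl)-5-(MenO)oxolan-2-one
Product: 26 (2S,3S)-2-(2-Ar-1,3-dithian-2-yl)-3-{hydroxy[(2S,3S)-2-Ar-3-(hydroxymethyl)-7-methoxy-2,3-dihydro-1-benzofuran-5-yl]methyl}butane-1,4-diol (both carbinol epimers)
Conditions: LiAlH4 (excess), THF, 0 °C; aqueous work-up
Reagents that add atoms: none
Why: Hydride reduction of the lactone acylal gives the 1,4-diol with loss of menthol (both carbons end as CH2OH) and cleaves the pivalate in the same operation, while the dithiane, the allyl ethers and the dihydrobenzofuran are inert.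

Step 18
Reactants: 26 (2S,3S)-2-(2-Ar-1,3-dithian-2-yl)-3-{hydroxy[(2S,3S)-2-Ar-3-(hydroxymethyl)-7-methoxy-2,3-dihydro-1-benzofuran-5-yl]methyl}butane-1,4-diol
Product: 27 (2S,3S)-3-(2-Ar-1,3-dithian-2-yl)-4-hydroxy-2-(hydroxymethyl)-1-[(2S,3S)-2-Ar-3-(hydroxymethyl)-7-methoxy-2,3-dihydro-1-benzofuran-5-yl]butan-1-one
Conditions: MnO2 (activated, excess), CH2Cl2/acetone, rt
Reagents that add atoms: none
Why: Chemoselective MnO2 oxidation converts only the benzylic alcohol to the aryl ketone, so both carbinol epimers converge and the three primary alcohols stay untouched.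

Step 19
Reactants: 27 (2S,3S)-3-(2-Ar-1,3-dithian-2-yl)-4-hydroxy-2-(hydroxymethyl)-1-[(2S,3S)-2-Ar-3-(hydroxymethyl)-7-methoxy-2,3-dihydro-1-benzofuran-5-yl]butan-1-one
Product: 28 (2S,3S)-1-Ar-2,3-bis(hydroxymethyl)-4-[(2S,3S)-2-Ar-3-(hydroxymethyl)-7-methoxy-2,3-dihydro-1-benzofuran-5-yl]butane-1,4-dione
Conditions: MeI (excess), CaCO3, MeCN/H2O (4:1), 45 °C
Reagents that add atoms: water, O
Why: Alkylative dethioketalisation, in which S-methylation turns the dithiane into a sulfonium leaving group and water hydrolyses the thionium ion to the ketone under near-neutral conditions that spare the allyl ethers (unlike divalent mercury salts).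

Step 20
Reactants: 28 (2S,3S)-1-Ar-2,3-bis(hydroxymethyl)-4-[(2S,3S)-2-Ar-3-(hydroxymethyl)-7-methoxy-2,3-dihydro-1-benzofuran-5-yl]butane-1,4-dione
Product: 30 [(2S,3S)-2-Ar-5-[(1S,3aS,4S,6aS)-4-Ar-tetrahydro-1H,3H-furo[3,4-c]furan-1-yl]-7-methoxy-2,3-dihydro-1-benzofuran-3-yl]methanol, via bis-hemiketal 29 (not isolated)
Conditions: Et3SiH (6 equiv), BF3·OEt2 (3 equiv), CH2Cl2, −78 °C; Et3N then aqueous NaHCO3 at −78 °C
Reagents that add atoms: none
Why: Ionic hydrogenation (reductive deoxygenation of hemiketals), in which the diketo diol closes to the cis-fused bis-hemiketal, BF3 ionises each tertiary benzylic hemiketal to an oxocarbenium ion much faster at −78 °C than it could ionise a secondary benzylic ether, and the silane delivers hydride to the convex face of the bicyclo[3.3.0] framework, so both new hydrogens are exo and both aryl groups endo (1S,4S).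

Step 21
Reactants: 30 [(2S,3S)-2-Ar-5-[(1S,3aS,4S,6aS)-4-Ar-tetrahydro-1H,3H-furo[3,4-c]furan-1-yl]-7-methoxy-2,3-dihydro-1-benzofuran-3-yl]methanol
Product: 31 4-[(1S,3aS,4S,6aS)-4-[(2S,3S)-2-(4-hydroxy-3-methoxyphenyl)-3-(hydroxymethyl)-7-methoxy-2,3-dihydro-1-benzofuran-5-yl]tetrahydro-1H,3H-furo[3,4-c]furan-1-yl]-2-methoxyphenol (target)
Conditions: Pd(PPh3)4 (5 mol %), morpholine (10 equiv), THF, rt
Reagents that add atoms: none
Why: Tsuji–Trost deallylation, in which zerovalent palladium ionises both aryl allyl ethers to π-allyl complexes that morpholine traps, under neutral conditions that leave the acid-labile benzylic ethers and every stereocentre untouched.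

**Compound list**

1 | ferulic acid, (2E)-3-(4-hydroxy-3-methoxyphenyl)prop-2-enoic acid | COc1cc(/C=C/C(O)=O)ccc1O | starting material
2 | prop-2-enyl (2E)-3-Ar-prop-2-enoate | C=CCOC(=O)/C=C/c1ccc(OCC=C)c(OC)c1 | intermediate
3 | (2E)-3-Ar-prop-2-en-1-ol | OC/C=C/c1ccc(OCC=C)c(OC)c1 | intermediate
4 | [(2S,3S)-3-Ar-oxiran-2-yl]methanol | OC[C@@H]1O[C@H]1c1ccc(OCC=C)c(OC)c1 | intermediate
5 | 5-bromovanillin | COc1cc(C=O)cc(Br)c1O | starting material
6 | 2-bromo-4-(1,3-dioxolan-2-yl)-6-methoxyphenol | COc1cc(C2OCCO2)cc(Br)c1O | intermediate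
7 | (2S,3R)-3-[2-bromo-4-(1,3-dioxolan-2-yl)-6-methoxyphenoxy]-3-Ar-propane-1,2-diol | O1CCOC1c1cc(OC)c(O[C@H](c2ccc(OCC=C)c(OC)c2)[C@@H](O)CO)c(Br)c1 | intermediate
8 | (2S,3R)-3-[2-bromo-4-(1,3-dioxolan-2-yl)-6-methoxyphenoxy]-2-hydroxy-3-Ar-propyl pivalate | O1CCOC1c1cc(OC)c(O[C@H](c2ccc(OCC=C)c(OC)c2)[C@@H](O)COC(=O)C(C)(C)C)c(Br)c1 | intermediate
9 | (2S,3R)-3-[2-bromo-4-(1,3-dioxolan-2-yl)-6-methoxyphenoxy]-2-(methylsulfonyloxy)-3-Ar-propyl pivalate | O1CCOC1c1cc(OC)c(O[C@H](c2ccc(OCC=C)c(OC)c2)[C@@H](OS(C)(=O)=O)COC(=O)C(C)(C)C)c(Br)c1 | intermediate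
10 | (2S,3R)-3-[2-bromo-4-(1,3-dioxolan-2-yl)-6-methoxyphenoxy]-1-hydroxy-3-Ar-propan-2-yl methanesulfonate (hydroxy mesylate, present as its alkoxide, formed in the flask) | O1CCOC1c1cc(OC)c(O[C@H](c2ccc(OCC=C)c(OC)c2)[C@@H](OS(C)(=O)=O)CO)c(Br)c1 | intermediate
11 | (2R)-2-{(R)-[2-bromo-4-(1,3-dioxolan-2-yl)-6-methoxyphenoxy](Ar)methyl}oxirane | O1CCOC1c1cc(OC)c(O[C@H](c2ccc(OCC=C)c(OC)c2)[C@H]2CO2)c(Br)c1 | intermediate
12 | (2R)-2-{(R)-[4-(1,3-dioxolan-2-yl)-2-lithio-6-methoxyphenoxy](Ar)methyl}oxirane (aryllithium, formed in the flask) | O1CCOC1c1cc(OC)c(O[C@H](c2ccc(OCC=C)c(OC)c2)[C@H]2CO2)c([Li])c1 | intermediate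
13 | [(2S,3S)-2-Ar-5-(1,3-dioxolan-2-yl)-7-methoxy-2,3-dihydro-1-benzofuran-3-yl]methanol (2,3-cis) | O1CCOC1c1cc(OC)c2c(c1)[C@@H](CO)[C@@H](c1ccc(OCC=C)c(OC)c1)O2 | intermediate
14 | [(2S,3S)-2-Ar-5-(1,3-dioxolan-2-yl)-7-methoxy-2,3-dihydro-1-benzofuran-3-yl]methyl pivalate | O1CCOC1c1cc(OC)c2c(c1)[C@@H](COC(=O)C(C)(C)C)[C@@H](c1ccc(OCC=C)c(OC)c1)O2 | intermediate
15 | [(2S,3S)-2-Ar-5-formyl-7-methoxy-2,3-dihydro-1-benzofuran-3-yl]methyl pivalate | O=Cc1cc(OC)c2c(c1)[C@@H](COC(=O)C(C)(C)C)[C@@H](c1ccc(OCC=C)c(OC)c1)O2 | intermediate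
16 | vanillin | COc1cc(C=O)ccc1O | starting material
17 | 3-methoxy-4-(prop-2-enyloxy)benzaldehyde | C=CCOc1ccc(C=O)cc1OC | intermediate
18 | 2-Ar-1,3-dithiane | C=CCOc1ccc(cc1OC)C1SCCCS1 | intermediate
19 | furfural | O=Cc1ccco1 | starting material
20 | 5-hydroxyfuran-2(5H)-one (racemic) | O=C1C=CC(O)O1 | intermediate
21 | (+)-menthol | C[C@H]1CC[C@@H]([C@H](C1)O)C(C)C | starting material
22 | (5S)-5-(MenO)furan-2(5H)-one | O=C1C=C[C@@H](O[C@H]2C[C@@H](C)CC[C@@H]2C(C)C)O1 | intermediate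
23 | 2-lithio-2-Ar-1,3-dithiane (formed in the flask) | [Li]C1(c2ccc(OCC=C)c(OC)c2)SCCCS1 | intermediate
24 | lithium (4S,5S)-4-(2-Ar-1,3-dithian-2-yl)-5-(MenO)-4,5-dihydrofuran-2-olate (lactone enolate, formed in the flask) | [Li]OC1=C[C@H](C2(c3ccc(OCC=C)c(OC)c3)SCCCS2)[C@@H](O[C@H]2C[C@@H](C)CC[C@@H]2C(C)C)O1 | intermediate
25 | (3R,4S,5S)-3-{hydroxy[(2S,3S)-2-Ar-7-methoxy-3-(pivaloyloxymethyl)-2,3-dihydro-1-benzofuran-5-yl]methyl}-4-(2-Ar-1,3-dithian-2-yl)-5-(MenO)oxolan-2-one (carbinol centre open) | O=C1O[C@H](O[C@H]2C[C@@H](C)CC[C@@H]2C(C)C)[C@@H](C2(c3ccc(OCC=C)c(OC)c3)SCCCS2)[C@@H]1C(O)c1cc(OC)c2c(c1)[C@@H](COC(=O)C(C)(C)C)[C@@H](c1ccc(OCC=C)c(OC)c1)O2 | intermediate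
26 | (2S,3S)-2-(2-Ar-1,3-dithian-2-yl)-3-{hydroxy[(2S,3S)-2-Ar-3-(hydroxymethyl)-7-methoxy-2,3-dihydro-1-benzofuran-5-yl]methyl}butane-1,4-diol (carbinol centre open) | OC[C@@H](C1(c2ccc(OCC=C)c(OC)c2)SCCCS1)[C@@H](CO)C(O)c1cc(OC)c2c(c1)[C@@H](CO)[C@@H](c1ccc(OCC=C)c(OC)c1)O2 | intermediate
27 | (2S,3S)-3-(2-Ar-1,3-dithian-2-yl)-4-hydroxy-2-(hydroxymethyl)-1-[(2S,3S)-2-Ar-3-(hydroxymethyl)-7-methoxy-2,3-dihydro-1-benzofuran-5-yl]butan-1-one | OC[C@@H](C1(c2ccc(OCC=C)c(OC)c2)SCCCS1)[C@@H](CO)C(=O)c1cc(OC)c2c(c1)[C@@H](CO)[C@@H](c1ccc(OCC=C)c(OC)c1)O2 | intermediate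
28 | (2S,3S)-1-Ar-2,3-bis(hydroxymethyl)-4-[(2S,3S)-2-Ar-3-(hydroxymethyl)-7-methoxy-2,3-dihydro-1-benzofuran-5-yl]butane-1,4-dione | OC[C@@H](C(=O)c1ccc(OCC=C)c(OC)c1)[C@@H](CO)C(=O)c1cc(OC)c2c(c1)[C@@H](CO)[C@@H](c1ccc(OCC=C)c(OC)c1)O2 | intermediate
29 | (3aS,6aS)-1-Ar-4-[(2S,3S)-2-Ar-3-(hydroxymethyl)-7-methoxy-2,3-dihydro-1-benzofuran-5-yl]tetrahydro-1H,3H-furo[3,4-c]furan-1,4-diol (bis-hemiketal, hemiketal centres open, formed in the flask) | COc1cc(C2(O)OC[C@@H]3[C@H]2COC3(O)c2cc(OC)c3c(c2)[C@@H](CO)[C@@H](c2ccc(OCC=C)c(OC)c2)O3)ccc1OCC=C | intermediate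
30 | [(2S,3S)-2-Ar-5-[(1S,3aS,4S,6aS)-4-Ar-tetrahydro-1H,3H-furo[3,4-c]furan-1-yl]-7-methoxy-2,3-dihydro-1-benzofuran-3-yl]methanol | COc1cc([C@H]2OC[C@@H]3[C@H]2CO[C@@H]3c2cc(OC)c3c(c2)[C@@H](CO)[C@@H](c2ccc(OCC=C)c(OC)c2)O3)ccc1OCC=C | intermediate
31 | 4-[(1S,3aS,4S,6aS)-4-[(2S,3S)-2-(4-hydroxy-3-methoxyphenyl)-3-(hydroxymethyl)-7-methoxy-2,3-dihydro-1-benzofuran-5-yl]tetrahydro-1H,3H-furo[3,4-c]furan-1-yl]-2-methoxyphenol | COc1cc([C@H]2OC[C@@H]3[C@H]2CO[C@@H]3c2cc(OC)c3c(c2)[C@@H](CO)[C@@H](c2ccc(O)c(OC)c2)O3)ccc1O | target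

**Counts**

Total step count: 21. Longest linear sequence: 16 steps (steps 1–3, 5–11, 16–21).

**Steps most likely to fail**

Step 5. The electron-rich aryl group can let the benzylic C–O bond of the epoxide ionise before the phenoxide arrives, which erodes the inversion and invites hydrolysis, and Payne rearrangement can divert the nucleophile to C1. The fallback sets out from 17 and 6 and returns at 8; it makes the ether from an alcohol instead of an epoxide and takes both stereocentres from an auxiliary aldol. A boron-mediated Evans syn-glycolate aldol of 17 with (4R)-4-benzyl-3-[(4-methoxybenzyloxy)acetyl]-1,3-oxazolidin-2-one (Bu2BOTf, i-Pr2NEt, CH2Cl2, −78 °C) should give the (2R,3S) syn-aldol imide F1. LiBH4 removes the auxiliary and gives the (1S,2S)-diol F2, and pivaloyl chloride/pyridine acylates its primary hydroxyl to give the hydroxy pivalate F3. Mitsunobu etherification of the benzylic alcohol with phenol 6 (PPh3, diisopropyl azodicarboxylate, toluene, 0 °C) inverts that centre and gives the aryl ether F4. 2,3-Dichloro-5,6-dicyano-1,4-benzoquinone in CH2Cl2/pH 7 buffer removes the 4-methoxybenzyl group and delivers 8.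

Step 9. The aryllithium may open the epoxide at the terminal carbon (6-endo, chroman-3-ol), or be quenched by proton transfer from the doubly activated benzylic C–H before it cyclises. The fallback sets out from 17 and 6 and returns at 13; it closes the same ring by carbenoid C–H insertion. NaBH4 reduces 17 to the benzyl alcohol F5, and Mitsunobu coupling with 6 gives the aryl benzyl ether F6. Bromine–lithium exchange (t-BuLi, −78 °C) and acylation with dimethyl oxalate give the α-keto ester F7. Tosylhydrazide gives the tosylhydrazone F8, which 1,8-diazabicyclo[5.4.0]undec-7-ene converts (Bamford–Stevens) into the aryldiazoacetate F9. Intramolecular 1,5 C–H insertion into the benzylic ether CH2, catalysed by dirhodium tetrakis[N-phthaloyl-tert-leucinate], Rh2(PTTL)4, is a reaction class that gives cis-2-aryl-2,3-dihydrobenzofuran-3-carboxylates; with the catalyst antipode that leads to the (2S,3R) series it should give the cis ester F10. LiAlH4 at −78 °C reduces the ester without epimerisation to 13.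

Step 20. The Lewis acid may ionise the benzylic ether bonds of the product or of the cis-dihydrobenzofuran, leading to epimerisation to exo-aryl or trans isomers or to reductive ring opening, and the oxocarbenium ions may lose a proton to enol ethers instead of accepting hydride. The fallback sets out from 28 and returns at 31; it changes the phenol protection before the reduction so that rings A and C are electron-poor while the Lewis acid is present. Pd(PPh3)4/morpholine removes both allyl groups from 28 and gives the bisphenol F11. Phenoxide-selective acetylation (Ac2O, K2CO3, acetone, 0 °C) gives the diacetate F12 with the primary alcohols still free. Et3SiH/BF3·OEt2 at −78 °C then gives the furofuran diacetate F13, whose acetoxy groups retard ionisation of the benzofuran C2–O and furofuran C1–O bonds. K2CO3/MeOH removes the acetates and gives 31.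

Further compounds
F1 | step 5 | (4R)-4-benzyl-3-[(2R,3S)-3-Ar-3-hydroxy-2-(4-methoxybenzyloxy)propanoyl]-1,3-oxazolidin-2-one | O=C1OC[C@@H](Cc2ccccc2)N1C(=O)[C@H](OCc1ccc(OC)cc1)[C@@H](O)c1ccc(OCC=C)c(OC)c1
F2 | step 5 | (1S,2S)-1-Ar-2-(4-methoxybenzyloxy)propane-1,3-diol | OC[C@H](OCc1ccc(OC)cc1)[C@@H](O)c1ccc(OCC=C)c(OC)c1
F3 | step 5 | (2S,3S)-3-Ar-3-hydroxy-2-(4-methoxybenzyloxy)propyl pivalate | CC(C)(C)C(=O)OC[C@H](OCc1ccc(OC)cc1)[C@@H](O)c1ccc(OCC=C)c(OC)c1
F4 | step 5 | (2S,3R)-3-Ar-3-[2-bromo-4-(1,3-dioxolan-2-yl)-6-methoxyphenoxy]-2-(4-methoxybenzyloxy)propyl pivalate | CC(C)(C)C(=O)OC[C@H](OCc1ccc(OC)cc1)[C@H](Oc1c(Br)cc(C2OCCO2)cc1OC)c1ccc(OCC=C)c(OC)c1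
F5 | step 9 | [3-methoxy-4-(prop-2-enyloxy)phenyl]methanol | OCc1ccc(OCC=C)c(OC)c1
F6 | step 9 | 2-[3-bromo-5-methoxy-4-(Ar-methoxy)phenyl]-1,3-dioxolane | COc1cc(C2OCCO2)cc(Br)c1OCc1ccc(OCC=C)c(OC)c1
F7 | step 9 | methyl 2-[5-(1,3-dioxolan-2-yl)-3-methoxy-2-(Ar-methoxy)phenyl]-2-oxoacetate | COC(=O)C(=O)c1cc(C2OCCO2)cc(OC)c1OCc1ccc(OCC=C)c(OC)c1
F8 | step 9 | methyl 2-[5-(1,3-dioxolan-2-yl)-3-methoxy-2-(Ar-methoxy)phenyl]-2-[(4-methylphenyl)sulfonylhydrazinylidene]acetate | COC(=O)C(=NNS(=O)(=O)c1ccc(C)cc1)c1cc(C2OCCO2)cc(OC)c1OCc1ccc(OCC=C)c(OC)c1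
F9 | step 9 | methyl 2-diazo-2-[5-(1,3-dioxolan-2-yl)-3-methoxy-2-(Ar-methoxy)phenyl]acetate | COC(=O)C(=[N+]=[N-])c1cc(C2OCCO2)cc(OC)c1OCc1ccc(OCC=C)c(OC)c1
F10 | step 9 | methyl (2S,3R)-2-Ar-5-(1,3-dioxolan-2-yl)-7-methoxy-2,3-dihydro-1-benzofuran-3-carboxylate (2,3-cis) | O1CCOC1c1cc(OC)c2c(c1)[C@@H](C(=O)OC)[C@@H](c1ccc(OCC=C)c(OC)c1)O2
F11 | step 20 | (2S,3S)-1-(4-hydroxy-3-methoxyphenyl)-4-[(2S,3S)-2-(4-hydroxy-3-methoxyphenyl)-3-(hydroxymethyl)-7-methoxy-2,3-dihydro-1-benzofuran-5-yl]-2,3-bis(hydroxymethyl)butane-1,4-dione | OC[C@@H](C(=O)c1ccc(O)c(OC)c1)[C@@H](CO)C(=O)c1cc(OC)c2c(c1)[C@@H](CO)[C@@H](c1ccc(O)c(OC)c1)O2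
F12 | step 20 | (2S,3S)-1-(4-acetoxy-3-methoxyphenyl)-4-[(2S,3S)-2-(4-acetoxy-3-methoxyphenyl)-3-(hydroxymethyl)-7-methoxy-2,3-dihydro-1-benzofuran-5-yl]-2,3-bis(hydroxymethyl)butane-1,4-dione | OC[C@@H](C(=O)c1ccc(OC(C)=O)c(OC)c1)[C@@H](CO)C(=O)c1cc(OC)c2c(c1)[C@@H](CO)[C@@H](c1ccc(OC(C)=O)c(OC)c1)O2
F13 | step 20 | 4-[(1S,3aS,4S,6aS)-4-[(2S,3S)-2-(4-acetoxy-3-methoxyphenyl)-3-(hydroxymethyl)-7-methoxy-2,3-dihydro-1-benzofuran-5-yl]tetrahydro-1H,3H-furo[3,4-c]furan-1-yl]-2-methoxyphenyl acetate | COc1cc([C@H]2OC[C@@H]3[C@H]2CO[C@@H]3c2cc(OC)c3c(c2)[C@@H](CO)[C@@H](c2ccc(OC(C)=O)c(OC)c2)O3)ccc1OC(C)=O
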